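**Retrosynthetic overview**

1. The target is the ester of two mirror-image halves (C12 carboxyl of the diol half A with the C13 hydroxyl of the free-acid half B); it is cut there, and each half is made from one antipode of cryptone.
2. Feature on which the route rests: in each half the carboxyl-bearing C10 lies between the allylic O8–C9H2 and the vinylic C11H of the seven-membered lactone C5–C7(=O)–O8–C9–C10=C11–C6, which is where a dihalocarbene carbon ends up after insertion into the enol ether O8–C9=C11 of a six-membered dihydropyran.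
3. Key disconnection: bromo-oxepine ⇒ trans-fused 2-silyloxy-3,4-dihydro-2H-pyran + CBr2 (C9–C10 and C10–C11 formed, C9–C11 broken); afterwards C9–OAc → CH2, C10–Br → C12 carboxyl, C7 acetal → lactone.
4. Dihydropyran ⇒ enol δ-lactone of a formyl acid (C9 from an allyl group, C7 from a hydroxymethyl group); ring A stereocentres come from cryptone by anti conjugate allylation (C6), anti hydroxymethylation (C5) and axial sulfonium-ylide addition (C4).
5. Order of ring formation in each half: ring A (aldol condensation), spiro-dioxolane, six-membered enol lactone (O8 ring), fused dibromocyclopropane, seven-membered oxepine.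

Key step: step 12

Locants (same in both halves): ring A = C1(i-Pr)–C2–C3–C4–C5–C6; C13 = CH2O carbon on C4; C7 = carbon on C5; C11–C9 = two-carbon chain on C6; C10 = inserted carbon, C12 its carboxyl carbon; O8 = ring oxygen between C7 and C9. "Series A" means: C1 is R, the C6 substituent is trans to i-Pr, C7 is trans to the C6 substituent, and at C4 the carbon C13 is cis to C7 (axial) while the C4 oxygen is equatorial. "Series B" is the mirror image. Steps 17–33 repeat steps 1–16 in series B and differ only in steps 30 and 33; step 28 is the mirror image of the key step.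

Remark: the sense of induction in steps 1 and 17 is assigned from the usual face-shielding model of diarylprolinol ether enamines ((R)-catalyst gives (R)-cryptone); since both catalyst antipodes are used, a reversed assignment would only exchange their roles.

**Half A (series A)**

Step 1
Reactants: 1 3-methylbutanal; 2 methyl vinyl ketone
Product: 4 (R)-cryptone [(R)-4-isopropylcyclohex-2-en-1-one], via keto aldehyde 3 (not isolated)
Conditions: (R)-2-[methoxy(diphenyl)methyl]pyrrolidine (5 mol %), ethyl 3,4-dihydroxybenzoate (20 mol %), neat, 4 °C; then LiOH, i-PrOH, rt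
Reagents that add atoms: none
Why: Enamine-catalysed asymmetric Michael addition followed by base-induced intramolecular aldol condensation (a Robinson-type annulation), in which the diaryl(methoxy)methyl group shields one face of the E-enamine and so sets C1, and the condensation is fast enough to carry this centre through.

Step 2
Reactants: 4 (R)-cryptone; 5 allylmagnesium bromide
Product: 6 {[(3R,4R)-3-allyl-4-isopropylcyclohex-1-en-1-yl]oxy}trimethylsilane (allyl on C6 trans to i-Pr; enol double bond C4=C5)
Conditions: CuBr·SMe2 (1.2 equiv), LiCl, Me3SiCl, THF, −78 °C; Et3N quench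
Reagents that add atoms: chlorotrimethylsilane, C[Si](C)(C)Cl
Why: Me3SiCl-assisted 1,4-addition of the allylcopper reagent, which enters the enone face opposite the neighbouring isopropyl group (C6 trans to C1) while the enolate is trapped regiospecifically on the C5 side as its silyl ether.

Step 3
Reactants: 6 silyl enol ether
Product: 7 (2R,3R,4R)-3-allyl-2-(hydroxymethyl)-4-isopropylcyclohexan-1-one
Conditions: 37 % aq. HCHO, Yb(OTf)3 (10 mol %), THF/H2O, rt
Reagents that add atoms: formaldehyde, C=O
Why: Lewis-acid-catalysed Mukaiyama aldol reaction (hydroxymethylation) in water, in which C7 is attached to C5 anti to the adjacent allyl group, the all-equatorial 2,3-trans ketone being also the thermodynamic epimer.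

Step 4
Reactants: 7 hydroxymethyl ketone
Product: 8 (2R,3R,4R)-3-allyl-4-isopropyl-2-{[(2-methoxypropan-2-yl)oxy]methyl}cyclohexan-1-one (MOP ether of 7)
Conditions: 2-methoxypropene, pyridinium p-toluenesulfonate (cat.), CH2Cl2, 0 °C
Reagents that add atoms: 2-methoxypropene, COC(C)=C
Why: Acid-catalysed addition of the primary alcohol to the enol ether (mixed-ketal formation) gives a base-stable ether without a new stereocentre, which prevents retro-aldol loss of C7 and attack of the C7 oxygen on the epoxide in the next two steps.

Step 5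
Reactants: 8 MOP ether
Product: 9 series A spiro-epoxide (oxirane C4–O–C13 with C13 axial and cis to C7; C7H2O-MOP; allyl on C6)
Conditions: Me3SI, KN(SiMe3)2, THF, −10 → 0 °C
Reagents that add atoms: trimethylsulfonium iodide, C[S+](C)C.[I-]
Why: Corey–Chaykovsky epoxidation, in which the small unstabilised sulfonium ylide adds irreversibly along the axial trajectory of the chair whose three substituents are equatorial, so that C13 becomes axial (cis to C7) and the C4 oxygen equatorial as in the target.

Step 6
Reactants: 9 spiro-epoxide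
Product: 10 series A diol (tertiary C4–OH and C13H2OH; C7H2O-MOP; allyl on C6)
Conditions: KOH, DMSO/H2O, 80 °C
Reagents that add atoms: water (as hydroxide), O
Why: SN2 opening of the epoxide by hydroxide at the unhindered CH2 terminus, which leaves the C4–O bond and with it the C4 configuration untouched, ketal and alkene being inert to base.

Step 7
Reactants: 10 diol
Product: 11 series A acetonide alcohol (C4–O/C13–O isopropylidene; free C7H2OH; allyl on C6)
Conditions: pyridinium p-toluenesulfonate (cat.), CH2Cl2, rt
Reagents that add atoms: none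
Why: Acid-catalysed transketalisation in which the isopropylidene carbon of the MOP ether passes to the 1,2-diol with loss of methanol, the five-membered spiro-dioxolane being the thermodynamic ketal (the 1,3-dioxane through the C7 oxygen would hold an axial methyl group against C13), so that the C7 hydroxyl is freed in the same operation.

Step 8
Reactants: 11 acetonide alcohol
Product: 12 series A acetonide acid (C7 = CO2H; allyl on C6)
Conditions: TEMPO (2,2,6,6-tetramethylpiperidin-1-oxyl, cat.), PhI(OAc)2, NaHCO3, MeCN/H2O, rt
Reagents that add atoms: water, O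
Why: Oxoammonium-mediated oxidation of the primary alcohol through the aldehyde hydrate to the carboxylic acid, which spares the alkene and the ketal and leaves C5 in its equatorial (thermodynamic) configuration.

Step 9
Reactants: 12 acetonide acid
Product: 13 series A formyl acid (C7 = CO2H, C9 = CHO; in equilibrium with its cyclic 6-hydroxy-δ-lactone form)
Conditions: O3, CH2Cl2, −78 °C; then PPh3, −78 °C → rt
Reagents that add atoms: ozone, [O-][O+]=O
Why: Ozonolysis of the terminal alkene with reductive work-up gives the C9 aldehyde, the ketal offering no acetal C–H to ozone.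

Step 10
Reactants: 13 formyl acid
Product: 14 series A enol δ-lactone (C5–C7(=O)–O8–C9H=C11H–C6, trans-fused to ring A)
Conditions: Ac2O, NaOAc, 100 °C
Reagents that add atoms: none
Why: Cyclodehydration of a δ-formyl acid to its enol lactone (acetylation of the pseudo-acid hydroxyl and loss of acetic acid under buffered conditions), which places O8 between C7 and C9 without ambiguity and does not touch the ketal.

Step 11
Reactants: 14 enol lactone
Product: 16 series A silyl acetal [C7H(OSi-i-Pr3)–O8–C9H=C11H; 2-(triisopropylsilyloxy)-3,4-dihydro-2H-pyran trans-fused to ring A with the C4 spiro-acetonide], via enol lactol 15 (not isolated)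
Conditions: i-Bu2AlH (1.1 equiv), CH2Cl2, −78 °C; aq. KNaC4H4O6 work-up; then i-Pr3SiOTf, 2,6-lutidine, CH2Cl2, −78 °C
Reagents that add atoms: triisopropylsilyl trifluoromethanesulfonate, CC(C)[Si](OS(=O)(=O)C(F)(F)F)(C(C)C)C(C)C
Why: Partial hydride reduction of the lactone stops at the aluminium hemiacetal at −78 °C (the known behaviour of iridoid-type enol δ-lactones) and the lactol hydroxyl is silylated at once so that ring opening to the dialdehyde cannot set in, C7 forming as an epimer mixture that is erased in step 16.

Step 12
Reactants: 16 silyl acetal; 17 bromoform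
Product: 19 series A bromo-oxepine acetate [C7H(OSi-i-Pr3)–O8–C9H(OAc)–C10(Br)=C11H; C7 and C9 as epimer mixtures], via dibromocyclopropane 18 (not isolated)
Conditions: CHBr3, KOt-Bu, pentane, −20 → 0 °C; filter, evaporate; then AgOAc, NaOAc, PhMe, 90 °C
Reagents that add atoms: bromoform (17), BrC(Br)Br; silver acetate, CC(=O)[O-].[Ag+]
Why: α-Elimination of CHBr3 with KOt-Bu gives CBr2, which adds in a concerted [2+1] fashion to the electron-rich enol ether C9=C11 and so forms C9–C10 and C10–C11; the cyclopropane 18 is necessarily cis-fused and the face of attack is irrelevant because C9 and C11 lose this stereochemistry again. AgOAc then removes the bromide that lies endo over the pyran ring while the shared bond C9–C11 opens in a disrotatory electrocyclic sense, which gives the ring-contained Z-allyl cation as the oxocarbenium ion O8=C9, and acetate adds to C9. The closest known reaction type is the dihalocarbene cyclopropanation of glycals and other 3,4-dihydro-2H-pyrans followed by silver-assisted expansion to 3-halo-2,7-dihydrooxepines. The three-membered ring closes by cheletropic addition, and the seven-membered ring arises not by cyclisation but by expansion of the six-membered ring through cleavage of its zero-atom bridge. No lasting stereocentre is created (C9 is an acetal epimer mixture removed in step 13, C7 stays an epimer mixture) and C1, C4, C5 and C6 are not touched. The step needs capture at C9 and not at C11, which the lone pair of O8 secures by localising the positive charge on C9, and it needs protecting groups that resist base and silver salt, which the ketal and the bulky, weakly donating silyl acetal are.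

Step 13
Reactants: 19 bromo-oxepine acetate
Product: 20 series A bromo-oxepine (C9H2; C10–Br; C7 silyl acetal; acetonide)
Conditions: Et3SiH, BF3·OEt2, CH2Cl2, −78 → −40 °C
Reagents that add atoms: none
Why: Ionic hydrogenation, in which the allylic anomeric acetate ionises far more readily than the bulky silyl acetal or the ketal and the oxocarbenium ion takes up hydride at C9, the carbon that carries most of the charge.

Step 14
Reactants: 20 bromo-oxepine
Product: 21 series A C12 carboxylic acid (C10–CO2H; C7 silyl acetal; acetonide)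
Conditions: Pd(PPh3)4 (5 mol %), CO (1 atm), H2O, Et3N, DMF, 60 °C; pH 5 work-up
Reagents that add atoms: carbon monoxide, [C-]#[O+]; water, O
Why: Palladium-catalysed hydroxycarbonylation of the alkenyl bromide (oxidative addition, CO insertion, hydrolysis of the acylpalladium) turns C10–Br into the C12 carboxyl without moving the double bond, and it is run while C7 is still an acetal so that no allylic ester is exposed to zerovalent palladium.

Step 15
Reactants: 21 silyl acetal acid
Product: 22 series A lactol acid (C7H(OH)–O8; C12 CO2H; acetonide)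
Conditions: Bu4NF, AcOH, THF, 0 °C → rt
Reagents that add atoms: none
Why: Fluoride-induced cleavage of the silyl acetal under buffered conditions frees the seven-membered lactol without disturbing the ketal.

Step 16
Reactants: 22 lactol acid
Product: 23 series A lactone acid (half A: C7 lactone, C12 CO2H, C4/C13 acetonide)
Conditions: TEMPO (cat.), PhI(OAc)2, CH2Cl2, rt
Reagents that add atoms: none
Why: Oxoammonium oxidation of the lactol to the lactone, the cis double bond and the trans ring fusion holding the hydroxy aldehyde in its cyclic form, so that both C7 epimers converge.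

**Half B (series B, mirror image)**

Step 17
Reactants: 1 3-methylbutanal; 2 methyl vinyl ketone
Product: 25 (S)-cryptone, via keto aldehyde 24 (not isolated)
Conditions: (S)-2-[methoxy(diphenyl)methyl]pyrrolidine (5 mol %), ethyl 3,4-dihydroxybenzoate (20 mol %), neat, 4 °C; then LiOH, i-PrOH, rt
Reagents that add atoms: none
Why: Same enamine-catalysed Michael addition and aldol condensation as step 1 with the antipodal catalyst, which sets C1 as S.

Step 18
Reactants: 25 (S)-cryptone; 5 allylmagnesium bromide
Product: 26 {[(3S,4S)-3-allyl-4-isopropylcyclohex-1-en-1-yl]oxy}trimethylsilane (enantiomer of 6)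
Conditions: CuBr·SMe2 (1.2 equiv), LiCl, Me3SiCl, THF, −78 °C; Et3N quench
Reagents that add atoms: chlorotrimethylsilane, C[Si](C)(C)Cl
Why: Mirror image of step 2 (anti 1,4-addition of allylcopper with silyl trapping), so C6 is again set trans to C1.

Step 19
Reactants: 26 silyl enol ether
Product: 27 (2S,3S,4S)-3-allyl-2-(hydroxymethyl)-4-isopropylcyclohexan-1-one
Conditions: 37 % aq. HCHO, Yb(OTf)3 (10 mol %), THF/H2O, rt
Reagents that add atoms: formaldehyde, C=O
Why: Mirror image of step 3 (aqueous Mukaiyama aldol hydroxymethylation), C7 entering anti to the allyl group.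

Step 20
Reactants: 27 hydroxymethyl ketone
Product: 28 MOP ether of 27 (enantiomer of 8)
Conditions: 2-methoxypropene, pyridinium p-toluenesulfonate (cat.), CH2Cl2, 0 °C
Reagents that add atoms: 2-methoxypropene, COC(C)=C
Why: Mirror image of step 4 (acid-catalysed mixed-ketal formation), no new stereocentre.

Step 21
Reactants: 28 MOP ether
Product: 29 series B spiro-epoxide (enantiomer of 9)
Conditions: Me3SI, KN(SiMe3)2, THF, −10 → 0 °C
Reagents that add atoms: trimethylsulfonium iodide, C[S+](C)C.[I-]
Why: Mirror image of step 5 (Corey–Chaykovsky epoxidation by axial attack), which sets C4 with C13 axial and cis to C7.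

Step 22
Reactants: 29 spiro-epoxide
Product: 30 series B diol (enantiomer of 10)
Conditions: KOH, DMSO/H2O, 80 °C
Reagents that add atoms: water (as hydroxide), O
Why: Mirror image of step 6 (SN2 epoxide opening at the CH2 terminus), C4 retained.

Step 23
Reactants: 30 diol
Product: 31 series B acetonide alcohol (enantiomer of 11)
Conditions: pyridinium p-toluenesulfonate (cat.), CH2Cl2, rt
Reagents that add atoms: none
Why: Mirror image of step 7 (transketalisation to the thermodynamic spiro-dioxolane with release of the C7 hydroxyl).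

Step 24
Reactants: 31 acetonide alcohol
Product: 32 series B acetonide acid (enantiomer of 12)
Conditions: TEMPO (cat.), PhI(OAc)2, NaHCO3, MeCN/H2O, rt
Reagents that add atoms: water, O
Why: Mirror image of step 8 (oxoammonium oxidation of the primary alcohol to the acid).

Step 25
Reactants: 32 acetonide acid
Product: 33 series B formyl acid (enantiomer of 13)
Conditions: O3, CH2Cl2, −78 °C; then PPh3, −78 °C → rt
Reagents that add atoms: ozone, [O-][O+]=O
Why: Mirror image of step 9 (ozonolysis with reductive work-up).

Step 26
Reactants: 33 formyl acid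
Product: 34 series B enol δ-lactone (enantiomer of 14)
Conditions: Ac2O, NaOAc, 100 °C
Reagents that add atoms: none
Why: Mirror image of step 10 (cyclodehydration of the δ-formyl acid to the enol lactone).

Step 27
Reactants: 34 enol lactone
Product: 36 series B silyl acetal (enantiomer of 16), via enol lactol 35 (not isolated)
Conditions: i-Bu2AlH (1.1 equiv), CH2Cl2, −78 °C; aq. KNaC4H4O6 work-up; then i-Pr3SiOTf, 2,6-lutidine, CH2Cl2, −78 °C
Reagents that add atoms: triisopropylsilyl trifluoromethanesulfonate, CC(C)[Si](OS(=O)(=O)C(F)(F)F)(C(C)C)C(C)C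
Why: Mirror image of step 11 (partial lactone reduction and immediate O-silylation of the enol lactol).

Step 28
Reactants: 36 silyl acetal; 17 bromoform
Product: 38 series B bromo-oxepine acetate (enantiomer of 19), via dibromocyclopropane 37 (not isolated)
Conditions: CHBr3, KOt-Bu, pentane, −20 → 0 °C; filter, evaporate; then AgOAc, NaOAc, PhMe, 90 °C
Reagents that add atoms: bromoform (17), BrC(Br)Br; silver acetate, CC(=O)[O-].[Ag+]
Why: Mirror image of step 12 (dibromocarbene cyclopropanation of the enol ether and silver-assisted disrotatory ring expansion with acetate capture at C9), governed by the same oxocarbenium control.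

Step 29
Reactants: 38 bromo-oxepine acetate
Product: 39 series B bromo-oxepine (enantiomer of 20)
Conditions: Et3SiH, BF3·OEt2, CH2Cl2, −78 → −40 °C
Reagents that add atoms: none
Why: Mirror image of step 13 (ionic hydrogenation of the allylic acetoxy acetal at C9).

Step 30
Reactants: 39 bromo-oxepine
Product: 40 series B 4-methoxybenzyl ester (C10–CO2CH2C6H4OMe; C7 silyl acetal; acetonide)
Conditions: Pd(PPh3)4 (5 mol %), CO (1 atm), 4-methoxybenzyl alcohol, Et3N, DMF, 60 °C
Reagents that add atoms: carbon monoxide, [C-]#[O+]; 4-methoxybenzyl alcohol, COc1ccc(CO)cc1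
Why: Palladium-catalysed alkoxycarbonylation of the alkenyl bromide with the benzylic alcohol as nucleophile gives the acid-labile ester that masks C12 of half B during the union.

Step 31
Reactants: 40 silyl acetal ester
Product: 41 series B lactol ester
Conditions: Bu4NF, AcOH, THF, 0 °C → rt
Reagents that add atoms: none
Why: Buffered fluoride cleavage of the silyl acetal as in step 15, the ester and the ketal being stable to these conditions.

Step 32
Reactants: 41 lactol ester
Product: 42 series B lactone ester (C7 lactone; C12 4-methoxybenzyl ester; acetonide)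
Conditions: TEMPO (cat.), PhI(OAc)2, CH2Cl2, rt
Reagents that add atoms: none
Why: Oxoammonium oxidation of the lactol to the lactone as in step 16.

Step 33
Reactants: 42 lactone ester
Product: 43 series B diol lactone ester (half B: free C4–OH and C13H2OH; C12 4-methoxybenzyl ester)
Conditions: AcOH/H2O (4:1), 40 °C
Reagents that add atoms: none
Why: Mild aqueous acid hydrolyses the spiro-ketal and leaves the 4-methoxybenzyl ester and the lactone intact, which frees the primary C13 hydroxyl.

**Union and end game**

Step 34
Reactants: 23 half A acid; 43 half B diol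
Product: 45 protected dimer (C12 of half A esterified with O–C13 of half B; acetonide on half A; 4-methoxybenzyl ester on half B), via mixed anhydride 44 (not isolated)
Conditions: 2,4,6-Cl3C6H2COCl, Et3N, THF, rt; then 43, 4-(dimethylamino)pyridine (DMAP), PhMe, rt
Reagents that add atoms: none
Why: Yamaguchi esterification, in which the mixed anhydride of 23 acylates the primary C13 hydroxyl of 43 under DMAP catalysis while the tertiary C4 hydroxyl is too hindered to compete.

Step 35
Reactants: 45 protected dimer
Product: 46 CNP0340505.1 (target)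
Conditions: TFA/H2O (9:1), 0 °C, short contact; toluene co-evaporation
Reagents that add atoms: none
Why: Acidolysis cleaves the 4-methoxybenzyl ester through the stabilised benzylic cation (trapped by water) and hydrolyses the isopropylidene ketal in the same cold, brief treatment, which limits migration of the lactone acyl group to the freed C13 hydroxyl.

**Compound list**

1 | 3-methylbutanal | CC(C)CC=O | starting material
2 | methyl vinyl ketone | CC(=O)C=C | starting material
3 | (R)-2-isopropyl-5-oxohexanal | CC(C)[C@@H](CCC(C)=O)C=O | intermediate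
4 | (R)-cryptone | CC(C)[C@H]1CCC(=O)C=C1 | intermediate
5 | allylmagnesium bromide | C=CC[Mg]Br | starting material
6 | {[(3R,4R)-3-allyl-4-isopropylcyclohex-1-en-1-yl]oxy}trimethylsilane | CC(C)[C@H]1CCC(O[Si](C)(C)C)=C[C@@H]1CC=C | intermediate
7 | (2R,3R,4R)-3-allyl-2-(hydroxymethyl)-4-isopropylcyclohexan-1-one | CC(C)[C@H]1CCC(=O)[C@@H](CO)[C@@H]1CC=C | intermediate
8 | MOP ether of 7 | CC(C)[C@H]1CCC(=O)[C@@H](COC(C)(C)OC)[C@@H]1CC=C | intermediate
9 | series A spiro-epoxide (C13 axial, cis to C7) | CC(C)[C@H]1CC[C@@]2(CO2)[C@@H](COC(C)(C)OC)[C@@H]1CC=C | intermediate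
10 | series A diol with C7H2O-MOP | CC(C)[C@H]1CC[C@@](O)(CO)[C@@H](COC(C)(C)OC)[C@@H]1CC=C | intermediate
11 | series A acetonide alcohol | CC(C)[C@H]1CC[C@@]3(COC(C)(C)O3)[C@@H](CO)[C@@H]1CC=C | intermediate
12 | series A acetonide acid | CC(C)[C@H]1CC[C@@]3(COC(C)(C)O3)[C@@H](C(=O)O)[C@@H]1CC=C | intermediate
13 | series A formyl acid | CC(C)[C@H]1CC[C@@]3(COC(C)(C)O3)[C@@H](C(=O)O)[C@@H]1CC=O | intermediate
14 | series A enol δ-lactone | CC(C)[C@H]1CC[C@@]3(COC(C)(C)O3)[C@H]2C(=O)OC=C[C@H]12 | intermediate
15 | series A enol lactol (C7 epimers) | CC(C)[C@H]1CC[C@@]3(COC(C)(C)O3)[C@H]2C(O)OC=C[C@H]12 | intermediate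
16 | series A 2-(triisopropylsilyloxy)dihydropyran (C7 epimers) | CC(C)[C@H]1CC[C@@]3(COC(C)(C)O3)[C@H]2C(O[Si](C(C)C)(C(C)C)C(C)C)OC=C[C@H]12 | intermediate
17 | bromoform | BrC(Br)Br | starting material
18 | series A dibromocyclopropane (C10Br2 across C9–C11) | CC(C)[C@H]1CC[C@@]3(COC(C)(C)O3)[C@H]2C(O[Si](C(C)C)(C(C)C)C(C)C)OC4C(Br)(Br)C4[C@H]12 | intermediate
19 | series A bromo-oxepine acetate (C7, C9 epimers) | CC(C)[C@H]1CC[C@@]3(COC(C)(C)O3)[C@H]2C(O[Si](C(C)C)(C(C)C)C(C)C)OC(OC(C)=O)C(Br)=C[C@H]12 | intermediate
20 | series A bromo-oxepine (C9H2) | CC(C)[C@H]1CC[C@@]3(COC(C)(C)O3)[C@H]2C(O[Si](C(C)C)(C(C)C)C(C)C)OCC(Br)=C[C@H]12 | intermediate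
21 | series A C12 acid, C7 silyl acetal | CC(C)[C@H]1CC[C@@]3(COC(C)(C)O3)[C@H]2C(O[Si](C(C)C)(C(C)C)C(C)C)OCC(C(=O)O)=C[C@H]12 | intermediate
22 | series A lactol acid | CC(C)[C@H]1CC[C@@]3(COC(C)(C)O3)[C@H]2C(O)OCC(C(=O)O)=C[C@H]12 | intermediate
23 | series A lactone acid (half A) | CC(C)[C@H]1CC[C@@]3(COC(C)(C)O3)[C@H]2C(=O)OCC(C(=O)O)=C[C@H]12 | intermediate
24 | (S)-2-isopropyl-5-oxohexanal | CC(C)[C@H](CCC(C)=O)C=O | intermediate
25 | (S)-cryptone | CC(C)[C@@H]1CCC(=O)C=C1 | intermediate
26 | {[(3S,4S)-3-allyl-4-isopropylcyclohex-1-en-1-yl]oxy}trimethylsilane | CC(C)[C@@H]1CCC(O[Si](C)(C)C)=C[C@H]1CC=C | intermediate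
27 | (2S,3S,4S)-3-allyl-2-(hydroxymethyl)-4-isopropylcyclohexan-1-one | CC(C)[C@@H]1CCC(=O)[C@H](CO)[C@H]1CC=C | intermediate
28 | MOP ether of 27 | CC(C)[C@@H]1CCC(=O)[C@H](COC(C)(C)OC)[C@H]1CC=C | intermediate
29 | series B spiro-epoxide | CC(C)[C@@H]1CC[C@]2(CO2)[C@H](COC(C)(C)OC)[C@H]1CC=C | intermediate
30 | series B diol with C7H2O-MOP | CC(C)[C@@H]1CC[C@](O)(CO)[C@H](COC(C)(C)OC)[C@H]1CC=C | intermediate
31 | series B acetonide alcohol | CC(C)[C@@H]1CC[C@]3(COC(C)(C)O3)[C@H](CO)[C@H]1CC=C | intermediate
32 | series B acetonide acid | CC(C)[C@@H]1CC[C@]3(COC(C)(C)O3)[C@H](C(=O)O)[C@H]1CC=C | intermediate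
33 | series B formyl acid | CC(C)[C@@H]1CC[C@]3(COC(C)(C)O3)[C@H](C(=O)O)[C@H]1CC=O | intermediate
34 | series B enol δ-lactone | CC(C)[C@@H]1CC[C@]3(COC(C)(C)O3)[C@@H]2C(=O)OC=C[C@@H]12 | intermediate
35 | series B enol lactol | CC(C)[C@@H]1CC[C@]3(COC(C)(C)O3)[C@@H]2C(O)OC=C[C@@H]12 | intermediate
36 | series B 2-(triisopropylsilyloxy)dihydropyran | CC(C)[C@@H]1CC[C@]3(COC(C)(C)O3)[C@@H]2C(O[Si](C(C)C)(C(C)C)C(C)C)OC=C[C@@H]12 | intermediate
37 | series B dibromocyclopropane | CC(C)[C@@H]1CC[C@]3(COC(C)(C)O3)[C@@H]2C(O[Si](C(C)C)(C(C)C)C(C)C)OC4C(Br)(Br)C4[C@@H]12 | intermediate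
38 | series B bromo-oxepine acetate | CC(C)[C@@H]1CC[C@]3(COC(C)(C)O3)[C@@H]2C(O[Si](C(C)C)(C(C)C)C(C)C)OC(OC(C)=O)C(Br)=C[C@@H]12 | intermediate
39 | series B bromo-oxepine (C9H2) | CC(C)[C@@H]1CC[C@]3(COC(C)(C)O3)[C@@H]2C(O[Si](C(C)C)(C(C)C)C(C)C)OCC(Br)=C[C@@H]12 | intermediate
40 | series B 4-methoxybenzyl ester, C7 silyl acetal | CC(C)[C@@H]1CC[C@]3(COC(C)(C)O3)[C@@H]2C(O[Si](C(C)C)(C(C)C)C(C)C)OCC(C(=O)OCc4ccc(OC)cc4)=C[C@@H]12 | intermediate
41 | series B lactol ester | CC(C)[C@@H]1CC[C@]3(COC(C)(C)O3)[C@@H]2C(O)OCC(C(=O)OCc4ccc(OC)cc4)=C[C@@H]12 | intermediate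
42 | series B lactone ester, acetonide | CC(C)[C@@H]1CC[C@]3(COC(C)(C)O3)[C@@H]2C(=O)OCC(C(=O)OCc4ccc(OC)cc4)=C[C@@H]12 | intermediate
43 | series B diol lactone ester (half B) | CC(C)[C@@H]1CC[C@](O)(CO)[C@@H]2C(=O)OCC(C(=O)OCc3ccc(OC)cc3)=C[C@@H]12 | intermediate
44 | mixed 2,4,6-trichlorobenzoic anhydride of 23 | CC(C)[C@H]1CC[C@@]3(COC(C)(C)O3)[C@H]2C(=O)OCC(C(=O)OC(=O)c4c(Cl)cc(Cl)cc4Cl)=C[C@H]12 | intermediate
45 | protected dimer (acetonide on half A, 4-methoxybenzyl ester on half B) | CC(C)[C@H]1CC[C@@]5(COC(C)(C)O5)[C@H]2C(=O)OCC(C(=O)OC[C@@]3(O)CC[C@@H](C(C)C)[C@@H]4C=C(C(=O)OCc6ccc(OC)cc6)COC(=O)[C@H]43)=C[C@H]12 | intermediate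
46 | CNP0340505.1 | CC(C)[C@H]1CC[C@@](O)(CO)[C@H]2C(=O)OCC(C(=O)OC[C@@]3(O)CC[C@@H](C(C)C)[C@@H]4C=C(C(=O)O)COC(=O)[C@H]43)=C[C@H]12 | target

**Step count**

Total: 35 steps (16 for half A, 17 for half B, 2 after the union). Longest linear sequence: 19 steps (steps 17–35).

**Steps most likely to fail**

1. Step 12 (key step; step 28 is the same reaction in series B). The silver-assisted ionisation of the trans-fused dibromocyclopropane may be sluggish, or the oxocarbenium ion may fragment at O8–C7 with loss of the silyl acetal before acetate captures it. The fallback closes the seven-membered ring by ring-closing metathesis instead of carbene insertion; it sets out from acid 12 and comes back at acid 23. The allyl group of 12 is isomerised with RuHCl(CO)(PPh3)3 in toluene at 80 °C to the (E)-prop-1-enyl acid F1. Its caesium salt (Cs2CO3, DMF) is alkylated with 2-(trimethylsilyl)ethyl 2-(bromomethyl)acrylate F2, made from commercial 2-(bromomethyl)acrylic acid and 2-(trimethylsilyl)ethanol with N,N'-diisopropylcarbodiimide and cat. DMAP, to give the diene diester F3. Second-generation Hoveyda–Grubbs catalyst (PhMe, 80 °C) then closes C10=C11 to the lactone 2-(trimethylsilyl)ethyl ester F4, and Bu4NF in THF at 0 °C cleaves this ester to 23. In series B the same sequence runs from acid 32 through the (E)-prop-1-enyl acid F5, with 4-methoxybenzyl 2-(bromomethyl)acrylate F6, to the diene diester F7, whose metathesis gives 42 directly.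

2. Step 16 (and its mirror image, step 32). The lactol may react through its open hydroxy-aldehyde tautomer, so that the allylic C9 alcohol is oxidised instead of the lactol C–H. The fallback oxidises the aldehyde form and then lactonises; it sets out from 22 and comes back at 23. Pinnick oxidation (NaClO2, NaH2PO4, 2-methylbut-2-ene, t-BuOH/H2O) of the tautomer mixture gives the hydroxy diacid F8. Carbodiimide lactonisation (EDC·HCl, cat. DMAP, CH2Cl2, high dilution) then joins the C7 carboxyl to the C9 hydroxyl and gives 23; the acrylic C12 acid has no feasible ring size open to it. In series B, 41 gives the hydroxy acid ester F9 and then 42 in the same way.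

3. Step 34. Acylation of the neopentyl-type C13 hydroxyl may be slow, which gives time for base-induced migration of the lactone acyl group from O8 to the C13 oxygen of 43. The fallback uses the carboxylate as nucleophile on a spiro-epoxide instead of the alcohol on an activated acid; it sets out from 43 and 23 and comes back at 45. 43 is sulfonylated at the primary hydroxyl (TsCl, pyridine, 0 °C) to the monotosylate F10, and NaH in THF at 0 °C closes the spiro-epoxide F11 with retention at C4. The caesium salt of 23 (Cs2CO3, DMF, 60 °C) opens F11 at its CH2 terminus (C13) to give 45.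

**Further compounds**

F1 | step 12 | series A (E)-prop-1-enyl acid | CC(C)[C@H]1CC[C@@]3(COC(C)(C)O3)[C@@H](C(=O)O)[C@@H]1/C=C/C
F2 | step 12 | 2-(trimethylsilyl)ethyl 2-(bromomethyl)acrylate | C=C(CBr)C(=O)OCC[Si](C)(C)C
F3 | step 12 | series A diene diester | CC(C)[C@H]1CC[C@@]3(COC(C)(C)O3)[C@@H](C(=O)OCC(=C)C(=O)OCC[Si](C)(C)C)[C@@H]1/C=C/C
F4 | step 12 | series A lactone 2-(trimethylsilyl)ethyl ester | CC(C)[C@H]1CC[C@@]3(COC(C)(C)O3)[C@H]2C(=O)OCC(C(=O)OCC[Si](C)(C)C)=C[C@H]12
F5 | step 28 | series B (E)-prop-1-enyl acid | CC(C)[C@@H]1CC[C@]3(COC(C)(C)O3)[C@H](C(=O)O)[C@H]1/C=C/C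
F6 | step 28 | 4-methoxybenzyl 2-(bromomethyl)acrylate | C=C(CBr)C(=O)OCc1ccc(OC)cc1
F7 | step 28 | series B diene diester | CC(C)[C@@H]1CC[C@]3(COC(C)(C)O3)[C@H](C(=O)OCC(=C)C(=O)OCc4ccc(OC)cc4)[C@H]1/C=C/C
F8 | step 16 | series A hydroxy diacid | CC(C)[C@H]1CC[C@@]3(COC(C)(C)O3)[C@@H](C(=O)O)[C@@H]1/C=C(\CO)C(=O)O
F9 | step 32 | series B hydroxy acid 4-methoxybenzyl ester | CC(C)[C@@H]1CC[C@]3(COC(C)(C)O3)[C@H](C(=O)O)[C@H]1/C=C(\CO)C(=O)OCc4ccc(OC)cc4
F10 | step 34 | series B C13 monotosylate | CC(C)[C@@H]1CC[C@](O)(COS(=O)(=O)c3ccc(C)cc3)[C@@H]2C(=O)OCC(C(=O)OCc4ccc(OC)cc4)=C[C@@H]12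
F11 | step 34 | series B spiro-epoxide lactone ester | CC(C)[C@@H]1CC[C@]3(CO3)[C@@H]2C(=O)OCC(C(=O)OCc4ccc(OC)cc4)=C[C@@H]12
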